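The data were computed with made-up constants; noise was put on by code.

Target leaks into its isomer. In the oak run the first reading already holds 69% target and 31% isomer of the product, an early split (kinetic control), and in the elm run target then turns slowly into isomer.

| setting | maple | oak | elm | flask |
|---|---|---|---|---|
| starting material | 1.1 M | 1.7 M | 0.77 M | 0.77 M |
| protic impurity | 0.0385 M | 0.0385 M | 0.019 M | 0.0385 M |
| remark | run made earlier | run made earlier | run made earlier |  |
| time |  |  |  | 15 d |

| run | time / d | target / % | isomer of the product / % |
|---|---|---|---|
| maple | 2.50 | 65 | 31 |
| maple | 6.00 | 63 | 30 |
| maple | 12.0 | 57 | 43 |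
| maple | 20.0 | 51 | 43 |
| oak | 1.25 | 69 | 31 |
| oak | 3.00 | 70 | 31 |
| oak | 8.00 | 68 | 31 |
| oak | 20.0 | 67 | 32 |
| elm | 1.25 | 67 | 33 |
| elm | 3.00 | 64 | 35 |
| elm | 8.00 | 52 | 46 |
| elm | 20.0 | 41 | 58 |

(each reading ± 1.5 percentage points)

- amounts and yields of target count crystals too
- given per volume of solution although it is solid: crystals
- steps thought possible: target <-> isomer of the product; starting material + protic impurity -> quenched substrate; crystals <-> target; starting material <-> isomer of the product; starting material <-> target

1. share of target in target plus isomer of the product at 15 min
2. share of target in target plus isomer of the product at 8.0 h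
3. share of target in target plus isomer of the product at 15 d
4. which of target and isomer of the product there is more of at 15 d

The reckoning here treats the isomer as a first-order lag towards a ceiling, and the ceiling is read from the oak run, whose isomer stays flat and reads 0.544 M at 20.0 d. In the elm run the gap below that ceiling shrinks from 0.290 M at 1.25 d to 0.0974 M at 20.0 d, so its rate constant reads 0.0582 /d. The maple run has twice the impurity of the elm run and 1.1 M of starting material against 0.77 M, yet this rate, started from its first reading, gives 42.8% isomer at 20.0 d, where it read 43%. At 6.00 d the same curve gives 34.4% where the run read 30%, but the reckoning here counts no lag.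

The flask has the starting material of the elm run but twice its impurity; its isomer is taken to start from the elm run's first reading, and the fraction of the gap left at 15 d, counted from 1.25 d, is 0.449. That puts the flask's isomer at 53.7% of the charge. Taking the whole impurity charge to quench 5.00% of the starting material, the target share reckons at 43.4%, and this reckoning has isomer ahead. The time 8.0 h is shorter than the time constant 17.2 d, so both early shares are reckoned near 69.0%, the split read in the oak run.

The forecast differs at the late time: it gave 68%, 68% and 53% (45% to 63%) with target ahead, holding that “the protic impurity seems to delay isomerisation until it is consumed”.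

The flask gives 71.2%, 70.2% and 42.6%, with isomer of the product ahead.

    target ⇌ isomer of the product (k = 0.0452 /h)
    starting material + protic impurity → quenched substrate (k = 1.84 /M/h)
    crystals ⇌ target, rate k3*(cs3 - [target]) while solid is left; crystals form when [target] > cs3 (solubility = 14.0 mM, k = 25.9 /h)
    starting material ⇌ isomer of the product (K = 163, k = 0.364 /h)
    starting material ⇌ target (K = 4.20, k = 0.915 /h)

The flask's isomer had reached 44.2% at 7.50 d, while protic impurity stood at 13.4% of its own charge. The same fraction left, applied to the neighbour flask charged with 1.3 M of starting material, gives 37.9% isomer, and that neighbour holds 36.6% at 15.0 d.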